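A flask of 0.23 M starting material, 0.414 M reagent and 0.218 M solid partner holds 1.80 equivalents of reagent, yet what counts is how much reagent a target molecule meets after it forms.

| setting | alder | birch | oak | elm | midnight | noon | dusk | spring |
|---|---|---|---|---|---|---|---|---|
| starting material | 0.23 M | 0.23 M | 0.23 M | 0.23 M | 0.23 M | 0.23 M | 0.23 M (in portions, 5, over 5.0 d) | 0.23 M (fed, over 5.0 d) |
| reagent | 0.414 M | 0.58 M | 0.91 M | 0.414 M | 0.414 M (fed, over 5.0 d) | 0.414 M | 0.414 M | 0.414 M |
| solid partner | 0.218 M | 0.218 M | 0.218 M | 0.44 M | 0.218 M | 0.218 M | 0.218 M | 0.218 M |
| remark | run made earlier | run made earlier | run made earlier | run made earlier | all else is in the flask from the start; the feed brings no volume worth counting | everything together at the start | first portion at the start, last at 5.0 d | all else is in the flask from the start; the feed brings no volume worth counting |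
| time |  |  |  |  | 8.0 d | 8.0 d | 8.0 d | 8.0 d |

- alder (time / d: target / %, over-reaction product / %): 1.67: 6, 0; 3.00: 10, 4; 5.00: 19, 10; 6.00: 20, 9; 8.00: 23, 14
- birch (time / d: target / %, over-reaction product / %): 0.417: 0, 0; 0.833: 0, 0; 1.25: 3, 0; 2.50: 11, 6; 5.00: 16, 20
- oak (time / d: target / %, over-reaction product / %): 0.417: 0, 0; 0.833: 0, 1; 1.25: 4, 2; 2.50: 9, 10; 5.00: 10, 35
- elm (time / d: target / %, over-reaction product / %): 1.04: 3, 0; 2.08: 7, 5; 3.00: 11, 2; 4.00: 18, 4; 5.00: 24, 6

(scatter of a reading: 1.5 percentage points)

1. the flask with the highest share of target in target plus over-reaction product ("all alike" if they lie within 1.5 percentage points) (midnight / noon / dusk / spring / all alike)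
2. share of target in target plus over-reaction product at the end, midnight
3. share of target in target plus over-reaction product at the end, noon
4. share of target in target plus over-reaction product at the end, dusk
5. share of target in target plus over-reaction product at the end, spring

- solid, in amounts per volume of the solution: solid partner
- what was read earlier has a scatter of 1.5 percentage points, one standard deviation
- at the start none of the solid partner is in solution

In alder, over-reaction product reads 0% at 1.67 d while target reads 6%, so over-reaction product is taken to come from target. The ledger of charged starting material at 8.00 d, for alder and so for noon, then runs: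

formed as target: 37.0%
still target: 23%
passed on to over-reaction product: 14%
in neither: 63.0%

Integrating the loss of a batch of target, d[target]/dt = −κ[reagent][target], gives the share (the selectivity):

share = exp(−κ [reagent] τ)

Here τ is the mean age of target, half the run while formation is steady. Oak charges 0.91 M reagent, but starting material and solid partner can take up to 0.448 M of it, so [reagent] falls below the charge during the run. Reckoned on the charge all the same, oak's last reading gives κ, an apparent over-reaction constant that reads low for that reason: 7.65 × 10⁻⁶ M⁻¹ s⁻¹.

Noon's ledger gives a share of 62.2%, so its target sees, on oak's scale, an effective level of 0.180 M, less than the charge. In dusk and spring, later starting material shortens τ to 2.75 d, but reagent stays higher. Between noon's level and the charge, the shares span 72.1% to 47.1%, and the middle level gives this reckoning 58.3% for both. In midnight, younger target and a later reagent level are taken to cancel, leaving noon's share.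

The forecast differs, with midnight best: midnight 71%, noon 63%, dusk 67%, spring 68%, since “Feeding reagent keeps its level low early”.

The flasks give midnight 60.0%, noon 61.6%, dusk 54.5%, spring 56.2%; noon stands highest.

    starting material + reagent → open intermediate (k = 9.80 × 10⁻⁶ M⁻¹ s⁻¹)
    reagent + fresh partner → second intermediate (k = 3.60 × 10⁻⁴ M⁻¹ s⁻¹)
    open intermediate + second intermediate → target (k = 1.70 × 10⁻⁵ M⁻¹ s⁻¹)
    2 second intermediate → homo product (k = 9.30 × 10⁻⁷ M⁻¹ s⁻¹)
    reagent + target → over-reaction product (k = 2.60 × 10⁻⁵ M⁻¹ s⁻¹)
    solid partner ⇌ fresh partner, rate k6*(cs6 - [fresh partner]) while solid is left; crystals form when [fresh partner] > cs6 (solubility = 0.0620 M, k = 1.90 × 10⁻⁵ s⁻¹)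

Spring keeps 17.2% of its reagent at 8.00 d against noon's 8.08%. In dusk at 1.22 d, reagent's half-life is 2.5 d on the path to second intermediate and 26 d on the path with starting material, ten times longer.

The neighbour of dusk with 0.57 M starting material ends with 3.09% of its reagent, less than noon, so noon's effective level and dusk's τ give 72.1%. That flask gives 72.6%.

The readings come from a simulation for an exercise.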